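From the first sample to 5.00 h the earlier runs stand still: L and D stay flat within the scatter, at yields that differ from run to run.

in all of them: E 0.10 M

|  | X | J | remark | time |
|---|---|---|---|---|
| north-west | 0.11 M | 1.4 mM | run made earlier |  |
| south | 0.11 M | 2.2 mM | run made earlier |  |
| south-east | 0.17 M | 1 mM | run made earlier |  |
| flask | 0.110 M | 1.0 mM |  | 6.0 h |

| run | time / h | L / % | D / % |
|---|---|---|---|
| north-west | 0.250 | 47.8 | 5.4 |
| north-west | 0.667 | 47.6 | 5.4 |
| north-west | 1.33 | 46.9 | 5.8 |
| north-west | 2.00 | 47.7 | 5.2 |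
| north-west | 3.00 | 47.7 | 4.6 |
| north-west | 4.00 | 48.0 | 6.1 |
| north-west | 5.00 | 48.6 | 5.0 |
| south | 0.250 | 55.3 | 6.2 |
| south | 0.667 | 56.1 | 6.4 |
| south | 1.33 | 56.3 | 6.2 |
| south | 2.00 | 55.3 | 5.8 |
| south | 3.00 | 57.0 | 5.8 |
| south | 4.00 | 56.0 | 6.5 |
| south | 5.00 | 56.0 | 7.1 |
| south-east | 0.417 | 24.2 | 2.3 |
| south-east | 1.33 | 22.8 | 1.1 |
| south-east | 2.00 | 23.4 | 3.2 |
| south-east | 3.00 | 22.7 | 2.1 |
| south-east | 5.00 | 23.1 | 2.6 |

(standard deviation of a reading: 0.5 percentage points)

1. ratio of L to D at 40 s
2. ratio of L to D at 15 min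
3. ratio of L to D at 6.0 h
4. which of L and D there is more of at 6.0 h



So I ask first what the end state of the flask is. L ends near 23.1%, 48.6% and 56.0% in the earlier runs, yet c(L)/c(D) does not follow it beyond the scatter, with J between 1 mM and 2.2 mM and X up to 0.17 M. Summing the readings of the earlier runs, L over D reads 9.08, and I carry this plateau ratio, c(L)/c(D) once the readings stop moving. For the flask I therefore expect that ratio at 15 min and 6.0 h, with L ahead of D. At 40 s there is no reading; if D is formed out of L, which the readings cannot tell, the ratio there lies above the plateau ratio.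

The forecast says 9, 9 and 9 with L ahead, keeping the plateau value at the early time too, of which it says that “the same ratio there is an extrapolation and deserves a wider range”. The flask gives 15.3 at 40 s, higher than the plateau ratio, then 9.11 at 15 min and 9.09 at 6.0 h, with L at 41.2% and D at 4.53% of the E charged.

    E + J → J + Q (k = 2.80 M⁻¹ s⁻¹)
    X + J + Q → J + L (k = 300 M⁻² s⁻¹)
    L + J ⇌ D + J, rate k3*[J]*[L] forward; the back reaction follows from the equilibrium constant (K = 0.110, k = 8.20 M⁻¹ s⁻¹)
    X + L → Z (k = 0.0480 M⁻¹ s⁻¹)

In this flask at the asked time L and D relax towards each other, by the step between them taken both ways, with a half-life of 0.140 min, far shorter than the 6.0 h of the run. That is thermodynamic control at the asked time, and L over the plateau ratio gives 4.54% of D, where the flask holds 4.53%. In the neighbouring flask with 0.40 M of E, L ends at 18.7% of the E charged there, which over the plateau ratio gives 2.06% of D, and that flask holds 2.05%.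

(The runs were computed from invented constants; the scatter is artificial.)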